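**Plan**

1. Numbering: C1 (benzoyl bridgehead), C2 (OMe), C3, C4 (C=O), C5 (prenyl bridgehead), C6, C7, C8 (CMe2), C9 (bridging C=O), C10–C13 (side chain on C7). The retrosynthesis removes the acetate and the C1 benzoyl group, then cuts C5–C9 and C1–C8 together.
2. Enabling feature: ring B (C1–C9–C5–C6–C7–C8) is a cyclobutane C5–C6–C7–C8 (acyl group on C5, CMe2 at C8, stereocentre C7) with the unit C9–C1 inserted into its C5–C8 bond. That cyclobutane is the four-membered ring of (−)-α-pinene.
3. Forward: ozonolysis opens the six-membered ring of pinene, a Wittig/reduction sequence builds the (E) side chain on C7, and the acetyl group is grown into the chain C4–C3–C2(OMe)=C1–C9O2H, with C3 blocked as a quaternary tert-butyl ester and C5 prenylated.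
4. Key step (one pot): a Lewis acid opens the cyclobutane to a dihydropyran (C8 parked on O4), the C9 acylium ion acylates C5 (ring A), the oxocarbenium ion releases the C8 cation, C1 captures it (ring B), and loss of isobutene and CO2 from C3 unveils the C2 enol ether.
5. Stereochemistry: C7 comes from (−)-α-pinene, C5 from acylation anti to the C7 chain on the dihydropyran, C1 from the geometry of the bicycle, the alkene geometry from the stabilised ylide.
6. End game: bridgehead benzoylation at C1, desilylation, acetylation.

Key step: step 11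

Remark: 2–6 are drawn with the cis ring substituents of pinene, 7–13 are mixtures of epimers at C5 and/or C3, and 10–13 are also mixtures of enol ether isomers; all these elements are erased or reset in step 11, so the SMILES leave them undefined where they are mixed.

**Route**

Step 1
Reactants: 1 (−)-α-pinene
Product: 2 (−)-cis-pinonaldehyde
Conditions: O3, CH2Cl2/MeOH, −78 °C; then Me2S, −78 °C → rt
Reagents that add atoms: ozone, O=[O+][O-]
Why: Ozonolysis with reductive work-up cleaves only the ring alkene, so the six-membered ring of pinene is opened to a methyl ketone (C4, C3) and an aldehyde (C11) while the cyclobutane and its C7 stereocentre stay as they are.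

Step 2
Reactants: 2 (−)-cis-pinonaldehyde
Product: 3 (E)-enal
Conditions: Ph3P=C(Me)CHO, toluene, 80 °C
Reagents that add atoms: 2-(triphenylphosphoranylidene)propanal, CC(C=O)=P(c1ccccc1)(c1ccccc1)c1ccccc1
Why: Wittig olefination with the formyl-stabilised ylide should take the aldehyde and not the hindered methyl ketone and should give the (E)-trisubstituted alkene, as stabilised ylides do.

Step 3
Reactants: 3 (E)-enal
Product: 4 allylic alcohol
Conditions: NaBH4, MeOH/CH2Cl2, −78 °C
Reagents that add atoms: none
Why: Chemoselective borohydride 1,2-reduction, since at −78 °C an aldehyde is reduced far faster than a hindered cyclobutyl methyl ketone.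

Step 4
Reactants: 4 allylic alcohol
Product: 5 silyl ether
Conditions: TBDPSCl, imidazole, DMF, 0 °C → rt
Reagents that add atoms: tert-butyl(chloro)diphenylsilane, CC(C)(C)[Si](Cl)(c1ccccc1)c1ccccc1
Why: Standard silylation of a primary alcohol gives an ether that should be inert to the amide bases, organometallic reagents and Lewis acids used up to step 12.

Step 5
Reactants: 5 silyl ether
Product: 6 tert-butyl β-keto ester
Conditions: LiN(i-Pr)2 (2.2 equiv), THF, −78 °C; Boc2O, −78 → 0 °C; then aq. NH4Cl
Reagents that add atoms: di-tert-butyl dicarbonate, CC(C)(C)OC(=O)OC(=O)OC(C)(C)C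
Why: Kinetic deprotonation takes the methyl group (C3), and C-acylation of the lithium enolate with the dicarbonate (Claisen-type acylation) should give the β-keto ester, which the second equivalent of base stores as its enolate.

Step 6
Reactants: 6 tert-butyl β-keto ester
Product: 7 C5-prenyl keto ester
Conditions: NaH, THF, 0 °C; n-BuLi, −10 °C; prenyl bromide, −78 → 0 °C; then aq. NH4Cl
Reagents that add atoms: prenyl bromide (1-bromo-3-methylbut-2-ene), CC(C)=CCBr
Why: γ-Alkylation of a β-keto ester dianion, in which the more basic carbanion at the cyclobutane methine C5 is the one alkylated; the configuration of the new quaternary centre does not matter because C5 becomes planar again in step 11.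

Step 7
Reactants: 7 C5-prenyl keto ester
Product: 8 C3,C5-diprenyl keto ester
Conditions: K2CO3, prenyl bromide, acetone, 50 °C
Reagents that add atoms: prenyl bromide (1-bromo-3-methylbut-2-ene), CC(C)=CCBr
Why: C-Alkylation of a β-keto ester with an allylic bromide under carbonate conditions should put the second prenyl group on C3, whose configuration is likewise erased later.

Step 8
Reactants: 8 C3,C5-diprenyl keto ester
Product: 9 triketo diester
Conditions: i-PrMgCl, THF, −40 °C; ClC(O)CH2CO2Me, −78 → 0 °C
Reagents that add atoms: methyl malonyl chloride (methyl 3-chloro-3-oxopropanoate), COC(=O)CC(Cl)=O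
Why: C-Acylation of the chelated magnesium enolate of a β-keto ester with an acid chloride (Claisen-type acylation) makes C3 quaternary, so that C3 can no longer enolise or act as a nucleophile and C2 can enolise only towards C1.

Step 9
Reactants: 9 triketo diester
Product: 10 β-methoxy enoate
Conditions: KN(SiMe3)2, 18-crown-6, THF, −78 °C; MeOTf
Reagents that add atoms: methyl trifluoromethanesulfonate, COS(=O)(=O)C(F)(F)F
Why: O-Alkylation of a crown-ether-separated potassium enolate with a hard methylating agent should give the enol ether, and because C1 carries the only acidic hydrogens the methoxy group is fixed on C2.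

Step 10
Reactants: 10 β-methoxy enoate
Product: 11 carboxylic acid
Conditions: LiOH, THF/MeOH/H2O, 40 °C; then 1 M HCl to pH 4, 0 °C
Reagents that add atoms: lithium hydroxide, [Li+].[OH-]
Why: Saponification should reach only the unhindered methyl ester, since the tert-butyl ester on quaternary C3 and the ketone between two quaternary carbons are shielded from hydroxide.

Step 11
Reactants: 11 carboxylic acid
Product: 14 bicyclic enol ether (1R,5R,7S), via dihydropyran acid 12 (not isolated), via acid chloride 13 (not isolated)
Conditions: Sc(OTf)3 (10 mol %), CH2Cl2, 0 °C; then 1-chloro-N,N,2-trimethylprop-1-en-1-amine, 0 °C; then AgOTf, 2,6-di-tert-butyl-4-methylpyridine, −78 → 0 °C; then TMSOTf (20 mol %), 0 °C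
Reagents that add atoms: none
Why: Proposed new method: Sc(OTf)3 chelates the β-keto ester of 11 and heterolyses the strained C5–C8 bond, the enolate oxygen O4 captures the tertiary C8 cation and dihydropyran 12 results (closest known types: acid-induced opening of pinane-derived cyclobutyl ketones at the gem-dimethyl carbon and ring expansion of donor–acceptor cyclobutanes). The chloroenamine turns the acid into chloride 13 and AgOTf ionises it to a methoxy-stabilised acylium ion, in which rotation about C1–C2 is free so that both enol ether isomers converge, and this ion C-acylates the tetrasubstituted enol ether at C5 (Friedel–Crafts-type acylation of an enol ether), closing ring A through C5–C9 in a 6-(enolendo)-exo-dig mode. Because C3 and C5 are now both quaternary, the oxocarbenium ion at C4 has no α-hydrogen to lose and can only expel C8 as the tertiary cation, which C1, the α-carbon of the new β-methoxy enone, captures (closest known type: biomimetic cation–enol ether cyclisation to bicyclo[3.3.1]nonanes), closing ring B through C1–C8 in a 6-(enolexo) mode; the C2 oxocarbenium ion then loses isobutene and CO2 from the C3 tert-butyl ester (TMSOTf helps) and leaves the C2 methyl enol ether conjugated to the C4 ketone. C5 is controlled by the C7 stereocentre through the dihydropyran ring: the acylium carbon adds axially to the half-chair on the face anti to the pseudo-equatorial C7 chain, so C9 ends trans to that chain, which is the 7-endo arrangement (chain syn to the C2–C4 bridge) once ring B has closed, while C1 is dictated by the geometry of the bicycle. The selectivities needed are C-acylation by the enol ether and not by a prenyl double bond, which the much higher nucleophilicity of the enol ether secures, and termination at C1 and not at C3 or oxygen, which the quaternary C3 ester (no C3 nucleophile, no proton loss from the C4 oxocarbenium ion) and the reversibility of O-alkylation under ionising conditions secure. Proton loss from the C8 cation is the main competing path; it is disfavoured by the low temperature and by the intramolecular six-membered capture, and the hindered pyridine only buffers the triflic acid that would otherwise attack the prenyl groups.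

Step 12
Reactants: 14 bicyclic enol ether
Product: 15 C1-benzoyl bicycle
Conditions: lithium 2,2,6,6-tetramethylpiperidide, THF, −78 °C; PhCOCl, −78 → −40 °C
Reagents that add atoms: benzoyl chloride, O=C(Cl)c1ccccc1
Why: Bridgehead deprotonation at C1, the only acidic position (α to the C9 ketone and γ to the C4 ketone through the enol ether), followed by C-acylation with the acid chloride is the established way to acylate bicyclo[3.3.1]nonane-trione methyl enol ethers, and the configuration of C1 is held by the bicycle.

Step 13
Reactants: 15 C1-benzoyl bicycle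
Product: 16 primary allylic alcohol
Conditions: HF·pyridine, pyridine/THF, 0 °C → rt
Reagents that add atoms: none
Why: Fluoride-mediated silyl ether cleavage under buffered, weakly acidic conditions should spare the vinylogous ester and the non-enolisable triketone array at C1, which a basic fluoride source could cleave by retro-Claisen reaction.

Step 14
Reactants: 16 primary allylic alcohol
Product: 17 target
Conditions: Ac2O, pyridine, DMAP (cat.), CH2Cl2, 0 °C
Reagents that add atoms: acetic anhydride, CC(=O)OC(C)=O
Why: DMAP-catalysed acetylation (nucleophilic catalysis) of the only hydroxyl group should give the allylic acetate without touching a stereocentre.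

**Compound list**

1 | (−)-α-pinene, (1S,5S)-2,6,6-trimethylbicyclo[3.1.1]hept-2-ene | CC1=CC[C@H]2C[C@@H]1C2(C)C | starting material
2 | (−)-cis-pinonaldehyde, 2-(cis-3-acetyl-2,2-dimethylcyclobutyl)acetaldehyde with the ring stereocentres of 1 | CC(=O)[C@@H]1C[C@H](CC=O)C1(C)C | intermediate
3 | (E)-4-(cis-3-acetyl-2,2-dimethylcyclobutyl)-2-methylbut-2-enal | CC(=O)[C@@H]1C[C@H](C/C=C(\C)C=O)C1(C)C | intermediate
4 | 1-[cis-3-((E)-4-hydroxy-3-methylbut-2-enyl)-2,2-dimethylcyclobutyl]ethanone | CC(=O)[C@@H]1C[C@H](C/C=C(\C)CO)C1(C)C | intermediate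
5 | tert-butyldiphenylsilyl ether of 4 | CC(=O)[C@@H]1C[C@H](C/C=C(\C)CO[Si](c2ccccc2)(c2ccccc2)C(C)(C)C)C1(C)C | intermediate
6 | tert-butyl 3-oxo-3-(cyclobutyl)propanoate from 5 (tert-butoxycarbonyl group on the former methyl carbon C3) | CC(C)(C)OC(=O)CC(=O)[C@@H]1C[C@H](C/C=C(\C)CO[Si](c2ccccc2)(c2ccccc2)C(C)(C)C)C1(C)C | intermediate
7 | 6 with a 3-methylbut-2-enyl group on the acyl-bearing cyclobutane carbon C5 (both C5 epimers) | CC(C)(C)OC(=O)CC(=O)C1(CC=C(C)C)C[C@H](C/C=C(\C)CO[Si](c2ccccc2)(c2ccccc2)C(C)(C)C)C1(C)C | intermediate
8 | 7 with a second 3-methylbut-2-enyl group on C3 (epimers at C3 and C5) | CC(C)(C)OC(=O)C(CC=C(C)C)C(=O)C1(CC=C(C)C)C[C@H](C/C=C(\C)CO[Si](c2ccccc2)(c2ccccc2)C(C)(C)C)C1(C)C | intermediate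
9 | 8 with a 3-methoxy-3-oxopropanoyl group on C3 (1-tert-butyl 5-methyl 2-acyl-2-prenyl-3-oxopentanedioate) | COC(=O)CC(=O)C(CC=C(C)C)(C(=O)OC(C)(C)C)C(=O)C1(CC=C(C)C)C[C@H](C/C=C(\C)CO[Si](c2ccccc2)(c2ccccc2)C(C)(C)C)C1(C)C | intermediate
10 | methyl enol ether of 9 at C2 (5-tert-butyl 1-methyl 4-acyl-3-methoxy-4-prenylpent-2-enedioate, enol ether isomers) | COC(=O)C=C(OC)C(CC=C(C)C)(C(=O)OC(C)(C)C)C(=O)C1(CC=C(C)C)C[C@H](C/C=C(\C)CO[Si](c2ccccc2)(c2ccccc2)C(C)(C)C)C1(C)C | intermediate
11 | C9 carboxylic acid from 10 | OC(=O)C=C(OC)C(CC=C(C)C)(C(=O)OC(C)(C)C)C(=O)C1(CC=C(C)C)C[C@H](C/C=C(\C)CO[Si](c2ccccc2)(c2ccccc2)C(C)(C)C)C1(C)C | intermediate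
12 | dihydropyran acid from ring expansion of 11 (O4 bonded to C8, enol ether C4=C5, not isolated) | OC(=O)C=C(OC)C(CC=C(C)C)(C(=O)OC(C)(C)C)C1=C(CC=C(C)C)C[C@H](C/C=C(\C)CO[Si](c2ccccc2)(c2ccccc2)C(C)(C)C)C(C)(C)O1 | intermediate
13 | acid chloride of 12 (not isolated) | O=C(Cl)C=C(OC)C(CC=C(C)C)(C(=O)OC(C)(C)C)C1=C(CC=C(C)C)C[C@H](C/C=C(\C)CO[Si](c2ccccc2)(c2ccccc2)C(C)(C)C)C(C)(C)O1 | intermediate
14 | (1R,5R,7S)-7-[(E)-4-(tert-butyldiphenylsilyloxy)-3-methylbut-2-enyl]-2-methoxy-8,8-dimethyl-3,5-bis(3-methylbut-2-enyl)bicyclo[3.3.1]non-2-ene-4,9-dione | COC1=C(CC=C(C)C)C(=O)[C@]2(CC=C(C)C)C[C@H](C/C=C(\C)CO[Si](c3ccccc3)(c3ccccc3)C(C)(C)C)C(C)(C)[C@H]1C2=O | intermediate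
15 | (1R,5S,7S)-1-benzoyl derivative of 14 | COC1=C(CC=C(C)C)C(=O)[C@]2(CC=C(C)C)C[C@H](C/C=C(\C)CO[Si](c3ccccc3)(c3ccccc3)C(C)(C)C)C(C)(C)[C@@]1(C(=O)c1ccccc1)C2=O | intermediate
16 | (1R,5S,7S)-1-benzoyl-7-[(E)-4-hydroxy-3-methylbut-2-enyl]-2-methoxy-8,8-dimethyl-3,5-bis(3-methylbut-2-enyl)bicyclo[3.3.1]non-2-ene-4,9-dione | COC1=C(CC=C(C)C)C(=O)[C@]2(CC=C(C)C)C[C@H](C/C=C(\C)CO)C(C)(C)[C@@]1(C(=O)c1ccccc1)C2=O | intermediate
17 | (1R,5S,7S)-7-[(E)-4-acetoxy-3-methylbut-2-enyl]-1-benzoyl-2-methoxy-8,8-dimethyl-3,5-bis(3-methylbut-2-enyl)bicyclo[3.3.1]non-2-ene-4,9-dione | COC1=C(CC=C(C)C)C(=O)[C@]2(CC=C(C)C)C[C@H](C/C=C(\C)COC(C)=O)C(C)(C)[C@@]1(C(=O)c1ccccc1)C2=O | target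

**Step count and risks**

Total step count: 14. Longest linear sequence: 14 steps (the route is linear from 1).

Steps most likely to fail:

Step 11 (proposed new method). The one-pot cascade may leak in several ways:
- the C8 cation may be lost by proton elimination or by cyclisation onto a prenyl double bond before C1 closes;
- the acylation at C5 may show poor facial selectivity, which would carry material into the 7-exo series;
- the tert-butyl ester may be lost too early, which would unblock C3.

The fallback uses known reactions one at a time. It sets out from 10 and comes back at 14. Ring opening of 10 alone with Sc(OTf)3 in CH2Cl2 (the known Lewis acid opening of pinane-type cyclobutyl ketones) should give dihydropyran ester F1. Hydrolysis of its enol ether (pyridinium p-toluenesulfonate, wet acetone) should give tertiary hydroxy ketone F2. Dieckmann condensation of F2 (LiN(SiMe3)2, THF, −78 → 0 °C; C5–H is the only enolisable position) should give cyclohexenedione F3 as a mixture at C5. Formic acid at room temperature should then ionise the tertiary alcohol and close C1–C8 (the known cation–enol ether cyclisation to bicyclo[3.3.1]nonanes) with loss of isobutene and CO2. Because the Dieckmann step does not control C5, this should give 14 together with its 7-exo diastereomer F4, which is removed by chromatography.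

Step 8. The hindered enolate may undergo O-acylation, or the acid chloride may form a ketene, instead of the C–C bond forming at the congested C3. The fallback sets out from 8 and comes back at 10. Electrophilic alkynylation of the enolate of 8 with 1-[(trimethylsilyl)ethynyl]-1,2-benziodoxol-3(1H)-one and Bu4NF in THF should make the quaternary centre with a slim electrophile and give α-ethynyl keto ester F5. Oxidative methoxycarbonylation of the terminal alkyne (PdCl2, CuCl2, NaOAc, CO, MeOH, room temperature) should give ynoate F6. Conjugate addition of methanol (PMe3 as catalyst, MeOH) should give 10 directly.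

Step 12. Deprotonation at the congested bridgehead may be incomplete, and the delocalised anion may undergo O-acylation. The fallback sets out from 14 and comes back at 15. The bridgehead lithium species (lithium 2,2,6,6-tetramethylpiperidide, THF, −78 °C) is trapped with benzaldehyde, a smaller and more reactive electrophile, to give bridgehead phenylcarbinol F7. Oxidation of F7 with 1,1,1-triacetoxy-1,1-dihydro-1,2-benziodoxol-3(1H)-one (NaHCO3, CH2Cl2) should give 15.

Further compounds
F1 | step 11 | dihydropyran methyl ester (ring-expanded 10) | COC(=O)C=C(OC)C(CC=C(C)C)(C(=O)OC(C)(C)C)C1=C(CC=C(C)C)C[C@H](C/C=C(\C)CO[Si](c2ccccc2)(c2ccccc2)C(C)(C)C)C(C)(C)O1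
F2 | step 11 | tertiary hydroxy ketone from hydrolysis of F1 | COC(=O)C=C(OC)C(CC=C(C)C)(C(=O)OC(C)(C)C)C(=O)C(CC=C(C)C)C[C@H](C/C=C(\C)CO[Si](c2ccccc2)(c2ccccc2)C(C)(C)C)C(C)(C)O
F3 | step 11 | 3-methoxycyclohex-2-ene-1,5-dione from Dieckmann closure of F2 (C5 epimers) | COC1=CC(=O)C(CC=C(C)C)(C[C@H](C/C=C(\C)CO[Si](c2ccccc2)(c2ccccc2)C(C)(C)C)C(C)(C)O)C(=O)C1(CC=C(C)C)C(=O)OC(C)(C)C
F4 | step 11 | 7-exo diastereomer of 14 | COC1=C(CC=C(C)C)C(=O)[C@@]2(CC=C(C)C)C[C@H](C/C=C(\C)CO[Si](c3ccccc3)(c3ccccc3)C(C)(C)C)C(C)(C)[C@@H]1C2=O
F5 | step 8 | α-ethynyl keto ester from 8 | C#CC(CC=C(C)C)(C(=O)OC(C)(C)C)C(=O)C1(CC=C(C)C)C[C@H](C/C=C(\C)CO[Si](c2ccccc2)(c2ccccc2)C(C)(C)C)C1(C)C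
F6 | step 8 | ynoate from methoxycarbonylation of F5 | COC(=O)C#CC(CC=C(C)C)(C(=O)OC(C)(C)C)C(=O)C1(CC=C(C)C)C[C@H](C/C=C(\C)CO[Si](c2ccccc2)(c2ccccc2)C(C)(C)C)C1(C)C
F7 | step 12 | bridgehead phenylcarbinol from 14 | COC1=C(CC=C(C)C)C(=O)[C@]2(CC=C(C)C)C[C@H](C/C=C(\C)CO[Si](c3ccccc3)(c3ccccc3)C(C)(C)C)C(C)(C)[C@@]1(C(O)c1ccccc1)C2=O
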